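**Plan**

1. Numbering of the carbocycle used below: C1 ketone carbon, C2 (heptenyl-bearing) and C3 (hydroxymethyl-bearing) alkene carbons, C4 carbinol, C5 (CH) and C6 (quaternary) oxirane carbons, C7 the CH2OH carbon.
2. Retrosynthesis: after C1 is returned to a carbinol, the carbocycle is cut at C3–C4 together with the C2–heptenyl bond (one palladium event), giving an acyclic epoxy 5-alkynal and (E)-heptenylboronic acid. Further cuts are C1–C2 (acetylide plus epoxy aldehyde), the side-chain C=C (cross-metathesis), the oxirane (Sharpless epoxidation) and the C6–allyl bond (Stille coupling), back to but-2-yne-1,4-diol.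
3. Forward: the oxirane ring is made first on an acyclic Z-allylic alcohol, then the side chain and the alkyne are attached. The six-membered carbocycle is closed last by a zerovalent-palladium trans-alkenylative ("anti-Wacker") cyclisation that also installs the heptenyl group.
4. Enabling feature: the tetrasubstituted C2=C3 alkene carries the C4 carbinol on C3 and an alkenyl group on C2, trans to each other. This is the retron of trans-addition of an aldehyde carbon and an alkenyl group across a C2≡C3 alkyne. The cis-fused C5–C6 oxirane holds C1 and C4 on one side, so the 5-alkynal is folded for closure.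
5. Stereochemistry: C5 and C6 come from the Sharpless epoxidation, and C4 from the ring closure under control of the neighbouring oxirane. Alkene geometries come from syn-hydrostannation/Stille (C1 and C4 cis), cross-metathesis (E enoate) and the E-boronic acid (E heptenyl).

Key step: step 11

Remark: C1 is carried from step 7 to step 13 as a mixture of carbinol epimers (unspecified in the SMILES), because step 14 oxidises it to the ketone and merges both.

**Step 1**
Reactants: 1 but-2-yne-1,4-diol
Product: 2 (E)-2-(tributylstannyl)but-2-ene-1,4-diol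
Conditions: Bu3SnH (1.1 equiv), PdCl2(PPh3)2 (2 mol %), THF, 0 °C to rt
Reagents that add atoms: tributyltin hydride, CCCC[SnH](CCCC)CCCC
Why: Palladium-catalysed hydrostannation is a syn addition and the symmetrical alkyne poses no regiochemical question, so the two CH2OH groups (later C1 and C4) should end up cis.

**Step 2**
Reactants: 2 (E)-2-(tributylstannyl)but-2-ene-1,4-diol
Product: 3 (E)-4-[(tert-butyldimethylsilyl)oxy]-2-(tributylstannyl)but-2-en-1-ol
Conditions: TBSCl (1.0 equiv), imidazole, CH2Cl2, −40 to −20 °C
Reagents that add atoms: tert-butyldimethylsilyl chloride, CC(C)(C)[Si](C)(C)Cl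
Why: Monosilylation under steric control: the hydroxyl next to the stannyl-bearing alkene carbon is shielded by the Bu3Sn group, so the remote primary hydroxyl (the C4 oxygen) should be silylated.

**Step 3**
Reactants: 3 (E)-4-[(tert-butyldimethylsilyl)oxy]-2-(tributylstannyl)but-2-en-1-ol; 4 allyl bromide
Product: 5 (Z)-4-[(tert-butyldimethylsilyl)oxy]-2-(prop-2-en-1-yl)but-2-en-1-ol
Conditions: Pd2(dba)3 (2.5 mol %), P(2-furyl)3 (10 mol %), CuI (10 mol %), DMF, 40 °C
Reagents that add atoms: none
Why: Stille coupling of an alkenylstannane with an allylic bromide proceeds with retention of alkene geometry, so the skipped diene should keep the two oxygenated carbons cis.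

**Step 4**
Reactants: 5 (Z)-4-[(tert-butyldimethylsilyl)oxy]-2-(prop-2-en-1-yl)but-2-en-1-ol
Product: 6 [(2R,3S)-3-{[(tert-butyldimethylsilyl)oxy]methyl}-2-(prop-2-en-1-yl)oxiran-2-yl]methanol
Conditions: Ti(OiPr)4 (20 mol %), D-(−)-diethyl tartrate (24 mol %), t-BuOOH (2 equiv), 4 Å MS, CH2Cl2, −20 °C
Reagents that add atoms: tert-butyl hydroperoxide, CC(C)(C)OO
Why: Sharpless asymmetric epoxidation: the primary allylic alkoxide binds titanium and the D-(−)-tartrate (the enantiomer opposite to the one that gives (2S)-epoxy alcohols from simple primary allylic alcohols) should direct oxygen to the face that gives the (2R,3S)-oxirane, stereospecifically cis, leaving the isolated terminal alkene untouched.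

**Step 5**
Reactants: 6 [(2R,3S)-3-{[(tert-butyldimethylsilyl)oxy]methyl}-2-(prop-2-en-1-yl)oxiran-2-yl]methanol; 7 tert-butyl methacrylate
Product: 8 tert-butyl (E)-4-[(2R,3S)-3-{[(tert-butyldimethylsilyl)oxy]methyl}-2-(hydroxymethyl)oxiran-2-yl]-2-methylbut-2-enoate
Conditions: second-generation Hoveyda–Grubbs catalyst (5 mol %), 7 (8 equiv), CH2Cl2, 40 °C
Reagents that add atoms: none
Why: Olefin cross-metathesis of a terminal alkene with a 1,1-disubstituted methacrylate gives the trisubstituted enoate under thermodynamic control, which should be the E isomer (chain trans to the ester).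

**Step 6**
Reactants: 8 tert-butyl (E)-4-[(2R,3S)-3-{[(tert-butyldimethylsilyl)oxy]methyl}-2-(hydroxymethyl)oxiran-2-yl]-2-methylbut-2-enoate
Product: 9 tert-butyl (E)-4-[(2S,3S)-3-{[(tert-butyldimethylsilyl)oxy]methyl}-2-formyloxiran-2-yl]-2-methylbut-2-enoate
Conditions: Dess–Martin periodinane, NaHCO3, CH2Cl2, 0 °C to rt
Reagents that add atoms: none
Why: Buffered Dess–Martin oxidation of the primary alcohol; the α-carbon is the quaternary oxirane carbon, so nothing can epimerise.

**Step 7**
Reactants: 9 tert-butyl (E)-4-[(2S,3S)-3-{[(tert-butyldimethylsilyl)oxy]methyl}-2-formyloxiran-2-yl]-2-methylbut-2-enoate; 10 4-methoxybenzyl propargyl ether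
Product: 12 tert-butyl (E)-4-[(2R,3S)-3-{[(tert-butyldimethylsilyl)oxy]methyl}-2-{(1RS)-1-hydroxy-4-[(4-methoxybenzyl)oxy]but-2-yn-1-yl}oxiran-2-yl]-2-methylbut-2-enoate, via lithiated propargyl ether 11 (not isolated)
Conditions: 10 (1.5 equiv), n-BuLi (1.4 equiv), THF, −78 °C; then 9, −78 °C; aq. NH4Cl
Reagents that add atoms: none
Why: 1,2-Addition of a lithium acetylide to the aldehyde at −78 °C, where the hindered ester and the oxirane are inert; the new C1 carbinol should form as an epimer mixture, which is of no consequence because C1 becomes the ketone.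

**Step 8**
Reactants: 12 propargylic alcohol (both C1 epimers)
Product: 13 tert-butyl (E)-4-[(2S,3S)-2-{(1RS)-1-[(tert-butyldimethylsilyl)oxy]-4-[(4-methoxybenzyl)oxy]but-2-yn-1-yl}-3-{[(tert-butyldimethylsilyl)oxy]methyl}oxiran-2-yl]-2-methylbut-2-enoate
Conditions: TBSOTf, 2,6-lutidine, CH2Cl2, −78 to 0 °C
Reagents that add atoms: tert-butyldimethylsilyl trifluoromethanesulfonate, CC(C)(C)[Si](C)(C)OS(=O)(=O)C(F)(F)F
Why: Silylation of a hindered secondary alcohol with a silyl triflate and a hindered pyridine base, which avoids a free alkoxide and therefore a Payne rearrangement of the adjacent oxirane.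

**Step 9**
Reactants: 13 bis-silyl ether
Product: 14 tert-butyl (E)-4-[(2S,3S)-2-{(1RS)-1-[(tert-butyldimethylsilyl)oxy]-4-[(4-methoxybenzyl)oxy]but-2-yn-1-yl}-3-(hydroxymethyl)oxiran-2-yl]-2-methylbut-2-enoate
Conditions: HF·pyridine, pyridine, THF, 0 °C
Reagents that add atoms: none
Why: Selective desilylation: the unhindered primary silyl ether should be cleaved by buffered HF·pyridine much faster than the secondary one flanked by a quaternary carbon.

**Step 10**
Reactants: 14 primary alcohol
Product: 15 tert-butyl (E)-4-[(2S,3R)-2-{(1RS)-1-[(tert-butyldimethylsilyl)oxy]-4-[(4-methoxybenzyl)oxy]but-2-yn-1-yl}-3-formyloxiran-2-yl]-2-methylbut-2-enoate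
Conditions: Dess–Martin periodinane, NaHCO3, CH2Cl2, 0 °C
Reagents that add atoms: none
Why: Buffered Dess–Martin oxidation gives the epoxy 5-alkynal under non-epimerising conditions; it should be used without delay.

**Step 11**
Reactants: 15 epoxy 5-alkynal (both C1 epimers); 16 (E)-hept-1-en-1-ylboronic acid
Product: 17 tert-butyl (E)-4-[(1S,2RS,5S,6S)-2-[(tert-butyldimethylsilyl)oxy]-3-[(E)-hept-1-en-1-yl]-5-hydroxy-4-{[(4-methoxybenzyl)oxy]methyl}-7-oxabicyclo[4.1.0]hept-3-en-1-yl]-2-methylbut-2-enoate
Conditions: Pd(PPh3)4 (5 mol %), 16 (1.5 equiv), degassed MeOH, 65 °C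
Reagents that add atoms: none
Why: Zerovalent palladium binds the C2≡C3 alkyne and the complexed alkyne attacks the methanol-activated aldehyde through C3 on the face opposite to the metal ("anti-Wacker" oxidative addition), giving a six-membered alkenylpalladium (divalent) alkoxide with Pd on C2; transmetalation from the alkenylboronic acid and reductive elimination then place the E-heptenyl group on C2 with retention, so that C4 and the heptenyl group are trans across the new C2=C3 bond, as the ring demands. The closest known reaction type is the Pd(PPh3)4-catalysed trans-selective arylative and alkenylative cyclisation of 5-alkynals with organoboronic acids in methanol, which gives 2,3-disubstituted cyclohex-2-en-1-ols. The carbocycle closes in the 6-endo-dig mode (bond C3–C4), both alkyne carbons becoming ring atoms. The only new stereocentre, C4, is controlled by the cis-fused oxirane next to the aldehyde: hydrogen bonding by the protic medium (methanol, boronic acid) should bridge the aldehyde oxygen and the oxirane oxygen, so the carbonyl is attacked in this syn arrangement and the hydroxyl ends up cis to the oxirane oxygen. The step needs 6-endo over 5-exo closure, which the internal alkyl-substituted alkyne, the PPh3-ligated catalyst and the cis-oxirane (C1 and C4 held on one side) should favour, and it needs the other groups to stay inert, which holds because neither silyl ether, PMB ether, oxirane nor enoate is an allylic or propargylic leaving group for zerovalent palladium. Both C1 epimers of 15 should undergo the same closure and are merged in step 14.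

**Step 12**
Reactants: 17 cyclohexenol
Product: 18 4-methoxybenzylidene acetal joining the C4 and C7 oxygens of 17 in a 1,3-dioxane (C1 silyl ether retained)
Conditions: DDQ (1.2 equiv), 4 Å MS, CH2Cl2, 0 °C
Reagents that add atoms: none
Why: DDQ-mediated oxidative acetalisation: the PMB ether is oxidised to an oxocarbenium ion that, under anhydrous conditions, is trapped by the neighbouring C4 hydroxyl, so the ether should become a six-membered acetal masking both oxygens without a separate protection step.

**Step 13**
Reactants: 18 acetal silyl ether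
Product: 19 C1 alcohol of acetal 18 (both C1 epimers)
Conditions: Bu4NF, AcOH (1:1), THF, 0 °C to rt
Reagents that add atoms: none
Why: Fluoride desilylation buffered with acetic acid, which keeps the liberated C1 alkoxide protonated (no oxirane migration); the acetal and the tert-butyl ester are stable to fluoride.

**Step 14**
Reactants: 19 C1 alcohol
Product: 20 epoxy enone (C1 ketone) carrying the 4-methoxybenzylidene acetal and the tert-butyl ester
Conditions: Dess–Martin periodinane, NaHCO3, CH2Cl2, 0 °C
Reagents that add atoms: none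
Why: Dess–Martin oxidation of the allylic alcohol gives the conjugated epoxy enone and merges both C1 epimers into one compound.

**Step 15**
Reactants: 20 epoxy enone
Product: 21 (E)-4-[(1S,5S,6S)-3-[(E)-hept-1-en-1-yl]-5-hydroxy-4-(hydroxymethyl)-2-oxo-7-oxabicyclo[4.1.0]hept-3-en-1-yl]-2-methylbut-2-enoic acid (CNP0332048.3)
Conditions: CF3CO2H/CH2Cl2/H2O (10:40:1), 0 °C to rt
Reagents that add atoms: none
Why: Acidolysis: aqueous trifluoroacetic acid should hydrolyse the 4-methoxybenzylidene acetal and cleave the tert-butyl ester (loss of 2-methylpropene) in one operation, while the oxirane is deactivated towards acid by the adjacent ketone.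

**Compound list**

1 | but-2-yne-1,4-diol | OCC#CCO | starting material
2 | (E)-2-(tributylstannyl)but-2-ene-1,4-diol | OC/C=C(\CO)[Sn](CCCC)(CCCC)CCCC | intermediate
3 | (E)-4-[(tert-butyldimethylsilyl)oxy]-2-(tributylstannyl)but-2-en-1-ol | CC(C)(C)[Si](C)(C)OC/C=C(\CO)[Sn](CCCC)(CCCC)CCCC | intermediate
4 | allyl bromide | C=CCBr | starting material
5 | (Z)-4-[(tert-butyldimethylsilyl)oxy]-2-(prop-2-en-1-yl)but-2-en-1-ol | CC(C)(C)[Si](C)(C)OC/C=C(\CO)CC=C | intermediate
6 | [(2R,3S)-3-{[(tert-butyldimethylsilyl)oxy]methyl}-2-(prop-2-en-1-yl)oxiran-2-yl]methanol | OC[C@@]1(CC=C)O[C@H]1CO[Si](C)(C)C(C)(C)C | intermediate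
7 | tert-butyl methacrylate | C=C(C)C(=O)OC(C)(C)C | starting material
8 | tert-butyl (E)-4-[(2R,3S)-3-{[(tert-butyldimethylsilyl)oxy]methyl}-2-(hydroxymethyl)oxiran-2-yl]-2-methylbut-2-enoate | OC[C@@]1(C/C=C(\C)C(=O)OC(C)(C)C)O[C@H]1CO[Si](C)(C)C(C)(C)C | intermediate
9 | tert-butyl (E)-4-[(2S,3S)-3-{[(tert-butyldimethylsilyl)oxy]methyl}-2-formyloxiran-2-yl]-2-methylbut-2-enoate | O=C[C@@]1(C/C=C(\C)C(=O)OC(C)(C)C)O[C@H]1CO[Si](C)(C)C(C)(C)C | intermediate
10 | 4-methoxybenzyl propargyl ether (1-methoxy-4-[(prop-2-yn-1-yloxy)methyl]benzene) | C#CCOCc1ccc(OC)cc1 | starting material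
11 | lithiated propargyl ether (lithium acetylide of 10) | [Li]C#CCOCc1ccc(OC)cc1 | intermediate
12 | propargylic alcohol, C1 epimer mixture: tert-butyl (E)-4-[(2R,3S)-3-{[(tert-butyldimethylsilyl)oxy]methyl}-2-{(1RS)-1-hydroxy-4-[(4-methoxybenzyl)oxy]but-2-yn-1-yl}oxiran-2-yl]-2-methylbut-2-enoate | OC(C#CCOCc1ccc(OC)cc1)[C@@]1(C/C=C(\C)C(=O)OC(C)(C)C)O[C@H]1CO[Si](C)(C)C(C)(C)C | intermediate
13 | bis-silyl ether (C1 and C4 oxygens silylated; oxirane 2S,3S; C1 epimer mixture) | CC(C)(C)[Si](C)(C)OC(C#CCOCc1ccc(OC)cc1)[C@@]1(C/C=C(\C)C(=O)OC(C)(C)C)O[C@H]1CO[Si](C)(C)C(C)(C)C | intermediate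
14 | primary alcohol (C4–OH free, C1 silyl ether; oxirane 2S,3S; C1 epimer mixture) | CC(C)(C)[Si](C)(C)OC(C#CCOCc1ccc(OC)cc1)[C@@]1(C/C=C(\C)C(=O)OC(C)(C)C)O[C@H]1CO | intermediate
15 | epoxy 5-alkynal (C4 aldehyde, C1 silyl ether; oxirane 2S,3R; C1 epimer mixture) | CC(C)(C)[Si](C)(C)OC(C#CCOCc1ccc(OC)cc1)[C@@]1(C/C=C(\C)C(=O)OC(C)(C)C)O[C@H]1C=O | intermediate
16 | (E)-hept-1-en-1-ylboronic acid | CCCCC/C=C/B(O)O | starting material
17 | cyclohexenol: tert-butyl (E)-4-[(1S,2RS,5S,6S)-2-[(tert-butyldimethylsilyl)oxy]-3-[(E)-hept-1-en-1-yl]-5-hydroxy-4-{[(4-methoxybenzyl)oxy]methyl}-7-oxabicyclo[4.1.0]hept-3-en-1-yl]-2-methylbut-2-enoate | CCCCC/C=C/C1=C(COCc2ccc(OC)cc2)[C@H](O)[C@@H]2O[C@]2(C/C=C(\C)C(=O)OC(C)(C)C)C1O[Si](C)(C)C(C)(C)C | intermediate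
18 | 4-methoxybenzylidene acetal of the C4 and C7 oxygens (1,3-dioxane), C1 silyl ether, tert-butyl ester; acetal carbon and C1 unspecified | CCCCC/C=C/C1=C2COC(c3ccc(OC)cc3)O[C@@H]2[C@@H]4O[C@]4(C/C=C(\C)C(=O)OC(C)(C)C)C1O[Si](C)(C)C(C)(C)C | intermediate
19 | C1 alcohol of the acetal (C1 epimer mixture) | CCCCC/C=C/C1=C2COC(c3ccc(OC)cc3)O[C@@H]2[C@@H]4O[C@]4(C/C=C(\C)C(=O)OC(C)(C)C)C1O | intermediate
20 | epoxy enone (C1 ketone) with 4-methoxybenzylidene acetal and tert-butyl ester | CCCCC/C=C/C1=C2COC(c3ccc(OC)cc3)O[C@@H]2[C@@H]4O[C@]4(C/C=C(\C)C(=O)OC(C)(C)C)C1=O | intermediate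
21 | (E)-4-[(1S,5S,6S)-3-[(E)-hept-1-en-1-yl]-5-hydroxy-4-(hydroxymethyl)-2-oxo-7-oxabicyclo[4.1.0]hept-3-en-1-yl]-2-methylbut-2-enoic acid (CNP0332048.3) | CCCCC/C=C/C1=C(CO)[C@H](O)[C@@H]2O[C@]2(C/C=C(\C)C(=O)O)C1=O | target

**Step count and risks**

Total step count: 15. Longest linear sequence: 15 steps (from but-2-yne-1,4-diol; compounds 4, 7, 10 and 16 are commercial).

Steps most likely to fail:

1. Step 11. The exocyclic aldehyde may be attacked on the wrong face (hydroxyl trans to the oxirane) if the hydrogen-bond bridge to the oxirane oxygen does not dominate, and some closure through the inner alkyne carbon may compete. Fallback: from 15 the same closure is run without regard to the C4 configuration, giving the C4-epimeric cyclohexenols F1. Dess–Martin oxidation then gives the C4 ketone, epoxy enone F2. Luche reduction (NaBH4, CeCl3·7H2O, MeOH, −78 °C) should deliver hydride to the ring ketone anti to the oxirane oxygen, the usual bias of 2,3-epoxycyclohexenones, and returns to 17. C4 is thus set by hydride delivery to a ring ketone and not in the C–C bond formation.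

2. Step 15. Acid-promoted breakdown of the product (oxirane opening, ionisation or trifluoroacetylation of the allylic alcohols) may compete with ester cleavage. Fallback: from 20 the acetal alone is hydrolysed with 80% aqueous acetic acid at rt to give the tert-butyl ester of the target F3. The ester is then cleaved without protic acid by TMSOTf/2,6-lutidine in CH2Cl2 at 0 °C (silyl ester with loss of 2-methylpropene; transient silyl ethers and the silyl ester are hydrolysed on mild aqueous work-up), reaching 21.

3. Step 12. DDQ may attack the electron-rich 1,3-diene or oxidise the free allylic alcohol in competition with the PMB ether. Fallback: the PMB ether is removed before the diene exists. From 15, DDQ in wet CH2Cl2 (pH 7 buffer) gives the alkynal with a free propargylic alcohol F4. The palladium closure of step 11 with 16 then gives the C4,C7-diol F5. Acid-catalysed transacetalisation (4-methoxybenzaldehyde dimethyl acetal, PPTS, CH2Cl2) returns to 18.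

**Further compounds**

F1 | step 11 | C4-epimer mixture of cyclohexenol 17 | CCCCC/C=C/C1=C(COCc2ccc(OC)cc2)C(O)[C@@H]2O[C@]2(C/C=C(\C)C(=O)OC(C)(C)C)C1O[Si](C)(C)C(C)(C)C
F2 | step 11 | C4 ketone (epoxy enone; C1 silyl ether, C7 PMB ether, tert-butyl ester) | CCCCC/C=C/C1=C(COCc2ccc(OC)cc2)C(=O)[C@@H]2O[C@]2(C/C=C(\C)C(=O)OC(C)(C)C)C1O[Si](C)(C)C(C)(C)C
F3 | step 15 | tert-butyl ester of the target | CCCCC/C=C/C1=C(CO)[C@H](O)[C@@H]2O[C@]2(C/C=C(\C)C(=O)OC(C)(C)C)C1=O
F4 | step 12 | epoxy 5-alkynal with free propargylic alcohol (C1 silyl ether) | CC(C)(C)[Si](C)(C)OC(C#CCO)[C@@]1(C/C=C(\C)C(=O)OC(C)(C)C)O[C@H]1C=O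
F5 | step 12 | C4,C7-diol of the cyclohexene (C1 silyl ether, tert-butyl ester) | CCCCC/C=C/C1=C(CO)[C@H](O)[C@@H]2O[C@]2(C/C=C(\C)C(=O)OC(C)(C)C)C1O[Si](C)(C)C(C)(C)C
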